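Longipinane numbering is used: C1 ketone, C2=C3(CH3), cyclobutane C4–C5–C11–C10, gem-dimethyl C6, carbinols C7 and C9, CH2 C8. The seven-membered ring is C5–C6–C7–C8–C9–C10–C11.
Retrosynthesis: cut both ester C–O bonds and return C7–OH/C9–OH to a C9 ketone. Then cut C6–C7 and C8–C9, so that C7–C8 leave as a vinyl group and C9 is bonded directly to C6 (five-membered ring C5–C6–C9–C10–C11 of a bicyclo[2.1.1]hexan-2-one). Then cut C2=C3 (aldol), C5–C11 and C4–C10 ([2+2]), C10=C11 and C4=C5 (Wittig), and C6–C9 (enamine acylation).
Forward: an acyclic triketone gives the cyclobutane and the five-membered ring together (crossed photocycloaddition). The cyclohexenone ring follows (aldol condensation). The five-membered ring is then grown by two carbons to the seven-membered ring (vinyl addition, alkoxy-radical scission and re-closure).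
Enabling feature: C7–C8–C9 lies between two fully substituted carbons, C6 (gem-dimethyl) and C10 (methyl-bearing cyclobutane carbon), which hang cis-1,3 from the puckered cyclobutane. A C9 carbinol wedged between them is strained, can fragment only to a tertiary radical, and holds that radical next to the vinyl ketone it releases. The rule of five rules out the four-carbon bridge by direct photocycloaddition.
Stereochemistry: C4, C5, C10 and C11 come from a chiral-amine desymmetrising aldol of the meso diketone (epimers funnel in). C7 comes from ligand-controlled copper–boryl conjugate addition, C9 from hydroxyl-directed anti reduction, and the Z-alkenes from angelic acid.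

Key step: step 8

Remark: the sense of induction of the chiral amine (step 6) and of the chiral diphosphine (step 10) cannot be derived safely for this skeleton. Both antipodes (or pseudo-antipodes) are available, and the one that gives the drawn configuration is meant.

Step 1
Reactants: 1 isobutyraldehyde; 2 morpholine
Product: 3 4-(2-methylprop-1-en-1-yl)morpholine
Conditions: p-TsOH (cat.), cyclohexane, Dean–Stark, reflux
Reagents that add atoms: none
Why: Acid-catalysed enamine condensation driven by azeotropic removal of water; the aldehyde has a single α-hydrogen, so only one enamine can form.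

Step 2
Reactants: 3 4-(2-methylprop-1-en-1-yl)morpholine; 4 propionyl chloride
Product: 6 2,2-dimethyl-3-oxopentanal, via acyl iminium chloride 5 (not isolated)
Conditions: Et2O, 0 °C to reflux; then H2O, rt
Reagents that add atoms: water, O
Why: Stork enamine C-acylation, in which the enamine β-carbon attacks the acid chloride to create quaternary C6 and the C6–C9 bond, and the iminium salt, which has no α-hydrogen to lose, is hydrolysed to the aldehyde.

Step 3
Reactants: 6 2,2-dimethyl-3-oxopentanal
Product: 7 2,2-dimethyl-3,4-dioxopentanal
Conditions: SeO2 (1.05 equiv), 1,4-dioxane–H2O (20:1), 90 °C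
Reagents that add atoms: selenium dioxide, O=[Se]=O
Why: Riley oxidation; the CH2 of the ethyl ketone is the only enolisable position, so the 1,2-diketone can form at one site only, and the reagent is limited to one equivalent to spare the new acetyl methyl group.

Step 4
Reactants: 7 2,2-dimethyl-3,4-dioxopentanal; 8 (acetylmethylene)triphenylphosphorane (2.3 equiv)
Product: 10 (3E,7E)-4,6,6-trimethyldeca-3,7-diene-2,5,9-trione, via enetrione 9 (not isolated)
Conditions: toluene, rt, then 90 °C
Reagents that add atoms: none
Why: Twofold Wittig olefination with a stabilised ylide, which takes the aldehyde first and then the activated, unhindered acetyl carbonyl of the 1,2-diketone while the neopentylic carbonyl (future C9) stays untouched; E geometry is expected but is irrelevant for step 5.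

Step 5
Reactants: 10 (3E,7E)-4,6,6-trimethyldeca-3,7-diene-2,5,9-trione
Product: 11 meso-5,6-diacetyl-1,3,3-trimethylbicyclo[2.1.1]hexan-2-one
Conditions: hν (350–366 nm, Pyrex), MeCN (5 mM), rt
Reagents that add atoms: none
Why: Intramolecular enone–alkene [2+2] photocycloaddition of a 1,5-hexadien-3-one, in which the triplet first closes the five-membered ring C5–C6–C9–C10–C11 by C11–C5 bonding (rule of five) to a biradical stabilised by acyl groups at C10 and C4 and then joins C10 to C4, so the crossed bicyclo[2.1.1]hexan-2-one should form whatever the alkene geometry, with C5/C10 fixed by the bridge and the acetyl-bearing C4/C11 formed as epimers that step 6 levels.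

Step 6
Reactants: 11 meso-5,6-diacetyl-1,3,3-trimethylbicyclo[2.1.1]hexan-2-one (with its C4/C11 epimers)
Product: 13 (4R,5S,10R,11R)-7,8-dinorlongipin-2-ene-1,9-dione, via ketol 12 (not isolated)
Conditions: 9-amino-9-deoxy-epi-quinine or 9-amino-9-deoxy-epi-quinidine (20 mol %, the pseudo-antipode that leads to the 4R,5S,10R,11R series), AcOH (40 mol %), 4 Å MS, toluene, 45 °C
Reagents that add atoms: none
Why: Primary-amine (enamine) catalysed 6-enolexo intramolecular aldol condensation of a 2,6-heptanedione unit: only the meso isomer with both acetyl groups on the face away from the C6–C9 bridge can close, the other epimers feed into it by enamine/enol equilibration at C4 and C11, and the chiral amine picks the acetyl on one enantiotopic side as the nucleophile, which turns C4, C5, C10 and C11 into the (4R,5S,10R,11R) set.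

Step 7
Reactants: 13 (4R,5S,10R,11R)-7,8-dinorlongipin-2-ene-1,9-dione; 14 vinylmagnesium bromide
Product: 17 (4R,5S,10R,11R)-9-hydroxy-9-vinyl-7,8-dinorlongipin-2-en-1-one (both C9 epimers), via lithium dienolate 15 (not isolated), via deconjugated carbinol 16 (not isolated)
Conditions: LiN(SiMe3)2 (1.1 equiv), THF, −78 °C; 14 (3 equiv), −78 to 0 °C; aq NH4Cl; then DBU (0.2 equiv), CH2Cl2, rt
Reagents that add atoms: none
Why: In situ enolate protection followed by Grignard 1,2-addition: the C1 enone is the only carbonyl with an acidic (γ-methyl) hydrogen and is masked as dienolate 15, while the non-enolisable, angle-strained, fenchone-like C9 ketone accepts the small vinyl nucleophile; DBU returns the exocyclic-methylene isomer 16 to the conjugated enone, and the new C9 centre needs no control because step 8 erases it.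

Step 8
Reactants: 17 (4R,5S,10R,11R)-9-hydroxy-9-vinyl-7,8-dinorlongipin-2-en-1-one
Product: 21 (4R,5S,10R,11R)-longipin-2-ene-1,9-dione, via alkoxy radical 18 (not isolated), via seco tertiary radical 19 (not isolated), via alpha-keto radical 20 (not isolated)
Conditions: [Ir(dF(CF3)ppy)2(5,5'-d(CF3)bpy)]PF6 (2 mol %), 2,4,6-collidine, CH2Cl2, blue LED (450 nm), rt
Reagents that add atoms: none
Why: The excited iridium photocatalyst and collidine take an electron and a proton from the tertiary O–H (proton-coupled electron transfer) to give alkoxy radical 18, whose β-scission of C9–C6 opens the strained five-membered ring C5–C6–C9–C10–C11 to the tertiary radical/vinyl ketone 19. Because C6 and C9 hang cis-1,3 from the puckered cyclobutane, the radical adds to the terminal vinyl carbon (7-endo-trig, Giese polarity) and closes the seven-membered ring C5–C6–C7–C8–C9–C10–C11 (and its twin through C4), after which alpha-keto radical 20 is reduced by the reduced photocatalyst and protonated by collidinium, so the step is a redox-neutral isomerisation. The closest known reaction type is the photocatalytic n to n+2 ring expansion of 1-vinylcycloalkanols. No new stereocentre is formed and the C9 carbinol centre is erased, so both epimers of 17 converge on one product. The step needs scission of a ring bond rather than of the vinyl bond, secured by ring strain and tertiary-radical formation, and endo rather than 6-exo closure, secured by the unsubstituted vinyl terminus and the polarity match. Scission of C9–C10 instead of C9–C6 would give the C7-ketone isomer of the same ring, which steps 9 to 11 would carry to the same diol 25 because C7 and C9 have the same local environment.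

Step 9
Reactants: 21 (4R,5S,10R,11R)-longipin-2-ene-1,9-dione
Product: 22 (4R,5S,10R,11R)-longipina-2,7-diene-1,9-dione
Conditions: IBX (2.5 equiv), DMSO–fluorobenzene (1:2), 75 °C
Reagents that add atoms: none
Why: IBX dehydrogenation through the enol: the C9 ketone can enolise only toward C8 because C10 is quaternary, desaturation stops at C7 because C6 is quaternary, and the C1 enone offers no α,β C–H pair (C11 is a bridgehead).

Step 10
Reactants: 22 (4R,5S,10R,11R)-longipina-2,7-diene-1,9-dione
Product: 24 (4R,5S,7S,10R,11R)-7-hydroxylongipin-2-ene-1,9-dione, via C7 pinacol boronate 23 (not isolated)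
Conditions: CuCl (5 mol %), NaOtBu (5 mol %), (R,S)-Taniaphos (6 mol %), B2pin2 (1.2 equiv), MeOH (2 equiv), THF, rt; then NaBO3·4H2O, THF–H2O, rt
Reagents that add atoms: bis(pinacolato)diboron, CC1(C)OB(OC1(C)C)B1OC(C)(C)C(C)(C)O1 (boron of 23); sodium perborate, [Na+].[O-]OB=O (oxygen of 24)
Why: Copper–boryl conjugate addition (β-borylation) and stereoretentive C–B oxidation: the disubstituted C7=C8 enone reacts while the β,β-disubstituted C2=C3 enone does not, and since the two faces of the flat C7=C8–C9=O unit are flanked alike by the C6 methyl groups the chiral diphosphine decides that boron, hence oxygen, enters C7 on the face turned toward C11 (7S).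

Step 11
Reactants: 24 (4R,5S,7S,10R,11R)-7-hydroxylongipin-2-ene-1,9-dione
Product: 25 (4R,5S,7S,9S,10R,11R)-7,9-dihydroxylongipin-2-en-1-one
Conditions: Me4NBH(OAc)3 (5 equiv), MeCN–AcOH (1:1), −25 to 0 °C
Reagents that add atoms: none
Why: Evans–Saksena reduction: the C7 hydroxyl exchanges onto boron and delivers hydride across the ring to the same face of the C9 carbonyl, which places the new C9 hydroxyl on the opposite face (1,3-anti, 9S), and the undirected C1 enone is not reduced by this mild reagent.

Step 12
Reactants: 25 (4R,5S,7S,9S,10R,11R)-7,9-dihydroxylongipin-2-en-1-one; 26 angelic acid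
Product: 27 (4R,5S,7S,9S,10R,11R)-7,9-bis(angeloyloxy)longipin-2-en-1-one
Conditions: 26 (6 equiv), 2,4,6-Cl3C6H2COCl, Et3N, toluene, rt; then 25, 85 °C
Reagents that add atoms: none
Why: Yamaguchi-type mixed-anhydride esterification run without a nucleophilic catalyst, which acylates both neopentylic alcohols at the less hindered angeloyl carbonyl and avoids the addition–elimination pathway that would isomerise the Z-angelate to the E-tiglate.

Compound list
1 | isobutyraldehyde | CC(C)C=O | starting material
2 | morpholine | C1COCCN1 | starting material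
3 | 4-(2-methylprop-1-en-1-yl)morpholine | CC(C)=CN1CCOCC1 | intermediate
4 | propionyl chloride | CCC(=O)Cl | starting material
5 | 4-(2,2-dimethyl-3-oxopentylidene)morpholin-4-ium chloride | CCC(=O)C(C)(C)C=[N+]1CCOCC1.[Cl-] | intermediate
6 | 2,2-dimethyl-3-oxopentanal | CCC(=O)C(C)(C)C=O | intermediate
7 | 2,2-dimethyl-3,4-dioxopentanal | CC(=O)C(=O)C(C)(C)C=O | intermediate
8 | (acetylmethylene)triphenylphosphorane | CC(=O)C=P(c1ccccc1)(c1ccccc1)c1ccccc1 | starting material
9 | (E)-4,4-dimethyloct-5-ene-2,3,7-trione | CC(=O)C(=O)C(C)(C)/C=C/C(C)=O | intermediate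
10 | (3E,7E)-4,6,6-trimethyldeca-3,7-diene-2,5,9-trione | CC(=O)/C=C(\C)C(=O)C(C)(C)/C=C/C(C)=O | intermediate
11 | meso-5,6-diacetyl-1,3,3-trimethylbicyclo[2.1.1]hexan-2-one, both acetyl groups on the face away from the C2–C3 bridge | CC(=O)[C@H]1[C@]2(C)C(=O)C(C)(C)[C@H]1[C@@H]2C(C)=O | intermediate
12 | 3-hydroxy-2,3-dihydro derivative of 13 (aldol adduct, C3 configuration immaterial) | O=C1[C@@]2(C)[C@@H]3C(=O)CC(C)(O)[C@H]2[C@@H]3C1(C)C | intermediate
13 | (4R,5S,10R,11R)-7,8-dinorlongipin-2-ene-1,9-dione (C9 bonded to C6) | O=C1[C@@]2(C)[C@@H]3C(=O)C=C(C)[C@H]2[C@@H]3C1(C)C | intermediate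
14 | vinylmagnesium bromide | C=C[Mg]Br | starting material
15 | lithium dienolate of 13 (C1 enolate, exocyclic methylene at C3) | O=C1[C@@]2(C)[C@@H]3C([O-])=CC(=C)[C@H]2[C@@H]3C1(C)C.[Li+] | intermediate
16 | 9-hydroxy-9-vinyl carbinol with C3 exocyclic methylene (deconjugated isomer of 17, C9 epimers) | C=CC1(O)[C@@]2(C)[C@@H]3C(=O)CC(=C)[C@H]2[C@@H]3C1(C)C | intermediate
17 | (4R,5S,10R,11R)-9-hydroxy-9-vinyl-7,8-dinorlongipin-2-en-1-one (C9 epimers, both used) | C=CC1(O)[C@@]2(C)[C@@H]3C(=O)C=C(C)[C@H]2[C@@H]3C1(C)C | intermediate
18 | C9 alkoxy radical of 17 | C=CC1([O])[C@@]2(C)[C@@H]3C(=O)C=C(C)[C@H]2[C@@H]3C1(C)C | intermediate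
19 | ring-opened C6 tertiary radical bearing the C10 acryloyl group | C=CC(=O)[C@@]1(C)[C@@H]2C(=O)C=C(C)[C@H]1[C@@H]2[C](C)C | intermediate
20 | ring-expanded C8 alpha-keto radical | C1[CH]C(=O)[C@@]2(C)[C@@H]3C(=O)C=C(C)[C@H]2[C@@H]3C1(C)C | intermediate
21 | (4R,5S,10R,11R)-longipin-2-ene-1,9-dione | C1CC(=O)[C@@]2(C)[C@@H]3C(=O)C=C(C)[C@H]2[C@@H]3C1(C)C | intermediate
22 | (4R,5S,10R,11R)-longipina-2,7-diene-1,9-dione | C1=CC(=O)[C@@]2(C)[C@@H]3C(=O)C=C(C)[C@H]2[C@@H]3C1(C)C | intermediate
23 | 7-(pinacolboryl)longipin-2-ene-1,9-dione, boron on the face turned toward C11 | CC1(C)OB(OC1(C)C)[C@H]2CC(=O)[C@@]3(C)[C@@H]4C(=O)C=C(C)[C@H]3[C@@H]4C2(C)C | intermediate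
24 | (4R,5S,7S,10R,11R)-7-hydroxylongipin-2-ene-1,9-dione | O[C@H]1CC(=O)[C@@]2(C)[C@@H]3C(=O)C=C(C)[C@H]2[C@@H]3C1(C)C | intermediate
25 | (4R,5S,7S,9S,10R,11R)-7,9-dihydroxylongipin-2-en-1-one | O[C@H]1C[C@H](O)[C@@]2(C)[C@@H]3C(=O)C=C(C)[C@H]2[C@@H]3C1(C)C | intermediate
26 | angelic acid, (Z)-2-methylbut-2-enoic acid | C/C=C(/C)C(=O)O | starting material
27 | (4R,5S,7S,9S,10R,11R)-7,9-bis(angeloyloxy)longipin-2-en-1-one | C/C=C(/C)C(=O)O[C@H]1C[C@H](OC(=O)/C(C)=C\C)[C@@]2(C)[C@@H]3C(=O)C=C(C)[C@H]2[C@@H]3C1(C)C | target

Total step count: 12. Longest linear sequence: 12 steps (1 to 27).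

Steps most likely to fail

Step 8. O–H activation of the crowded carbinol may be slow. The ring-opened radical may also be lost by hydrogen transfer or disproportionation before it re-closes. The fallback sets out from 17 and comes back at 21, and it separates the cut from the re-closure. Hypoiodite (Suárez) fragmentation with PhI(OAc)2 and I2 under visible light in CH2Cl2 should open the same C9–C6 bond and trap the radical as the tertiary iodide F1. DBU then removes hydrogen iodide to give the isopropenyl acryloyl seco dienone F2. A reductive olefin coupling started by hydrogen-atom transfer (Fe(acac)3, PhSiH3, EtOH, 60 °C) regenerates the C6 tertiary radical from the isopropenyl group. Giese addition to the vinyl ketone then closes C6–C7 and gives 21.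

Step 6. Closure to the strained tricycle may be thermodynamically reluctant, and epimerisation at C4/C11 may lag behind catalyst decay. A reversible parasitic aldol addition onto the C9 ketone may hold material back, and the enantiotopic-group selection may erode at the temperature needed. The fallback sets out from 11 and comes back at 21, and it postpones the aldol until the ring has grown.
- Ethylene glycol with p-TsOH (benzene, Dean–Stark) ketalises only the two methyl ketones and gives the bis(dioxolane) F3.
- Vinylmagnesium bromide adds to the free hindered ketone to give the vinyl carbinol F4.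
- The photocatalytic conditions of step 8 expand the ring to the bicyclo[4.1.1]octanone bis(dioxolane) F5.
- Aqueous HCl in THF releases the diacetyl ketone F6.
- The amine-catalysed desymmetrising aldol condensation of step 6, now on the less strained bicyclo[4.1.1]octane, gives 21.

This order also removes the need for step 7.

Step 7. Incomplete dienolate formation would allow 1,2-addition at C1. Addition at the hindered C9 carbonyl may be sluggish, and proton exchange between dienolate and product alkoxide may unmask the enone. The fallback sets out from 13 and comes back at 17, and it uses an isolable protecting group. TBSOTf with Et3N in CH2Cl2 converts the enone into the silyl dienol ether F7. Vinylmagnesium bromide with CeCl3 in THF at −78 °C adds to C9 to give the silyl-protected vinyl carbinol F8. TBAF buffered with AcOH removes silicon with γ-protonation and returns the conjugated enone 17.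

Further compounds
F1 | step 8 | ring-opened vinyl ketone with tertiary iodide at C6 | C=CC(=O)[C@@]1(C)[C@@H]2C(=O)C=C(C)[C@H]1[C@@H]2C(C)(C)I
F2 | step 8 | 10-acryloyl-5-isopropenyl seco dienone | C=CC(=O)[C@@]1(C)[C@@H]2C(=O)C=C(C)[C@H]1[C@@H]2C(C)=C
F3 | step 6 | bis(ethylene ketal) of 11 | CC1(OCCO1)[C@H]2[C@]3(C)C(=O)C(C)(C)[C@H]2[C@@H]3C4(C)OCCO4
F4 | step 6 | 2-vinyl-2-hydroxy derivative of F3 (racemic, carbinol centre undefined) | CC1(OCCO1)[C@H]2[C@]3(C)C(O)(C=C)C(C)(C)[C@H]2[C@@H]3C4(C)OCCO4
F5 | step 6 | 7,8-bis(2-methyl-1,3-dioxolan-2-yl)-1,5,5-trimethylbicyclo[4.1.1]octan-2-one | CC1(OCCO1)[C@H]2[C@]3(C)C(=O)CCC(C)(C)[C@H]2[C@@H]3C4(C)OCCO4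
F6 | step 6 | meso-7,8-diacetyl-1,5,5-trimethylbicyclo[4.1.1]octan-2-one | CC(=O)[C@H]1[C@]2(C)C(=O)CCC(C)(C)[C@H]1[C@@H]2C(C)=O
F7 | step 7 | tert-butyldimethylsilyl dienol ether of 13 | O=C1[C@@]2(C)[C@@H]3C(O[Si](C)(C)C(C)(C)C)=CC(=C)[C@H]2[C@@H]3C1(C)C
F8 | step 7 | 9-hydroxy-9-vinyl derivative of F7 (C9 epimers) | C=CC1(O)[C@@]2(C)[C@@H]3C(O[Si](C)(C)C(C)(C)C)=CC(=C)[C@H]2[C@@H]3C1(C)C
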